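**Retrosynthetic overview**

1. The target tetramer (17) ⇐ global hydrogenolysis (20 benzyl ethers and one C8–Br cap) of the protected tetramer 16.
2. 16 ⇐ central C4(unit 2)–C8(unit 3) bond, made by a new gold-catalysed activation of the latent C4 ortho-alkynylaryl thioether of upper dimer 10 in the presence of lower dimer 15.
3. 10 ⇐ C4(unit 1)–C8(unit 2) bond from bromo-capped C4 ether donor 9 and thioether acceptor 7 (hard Lewis acid; the thioether stays latent). 15 ⇐ C4(unit 3)–C8(unit 4) bond from ether donor 5 and penta-O-benzylcatechin 14.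
4. 5, 7, 9 and 14 ⇐ (−)-epicatechin and (+)-catechin by benzylation, DDQ C4–H etherification, NBS bromination, thio exchange and Sonogashira coupling.
5. No ring is built: all four chroman units (ring C with its C2/C3 centres) come from the chiral pool. The interflavan bonds are formed in the order unit 3–unit 4, unit 1–unit 2, unit 2–unit 3, and each new C4 centre is set by attack anti to the 2-aryl and 3-O groups.

Assumption: α/β refer to the usual flavan drawing (ring A left, O1 up; the 2R aryl group is α), units are counted 1 (top) to 4 (catechin), and reagents that only deliver atoms (benzyl bromide and the like) are given with SMILES on the reagent line without a compound number.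

**Route**

Step 1
Reactants: 1 (−)-epicatechin
Product: 2 tetra-O-benzyl-(−)-epicatechin (5,7,3',4'-OBn; 3-OH free)
Conditions: BnBr (4.4 equiv), K2CO3, DMF, 0 °C → rt
Reagents that add atoms: benzyl bromide (BrCc1ccccc1)
Why: Williamson ether synthesis in which K2CO3 deprotonates only the four phenols, so the secondary 3-OH stays free and no stereocentre is touched.

Step 2
Reactants: 2 tetra-O-benzyl-(−)-epicatechin
Product: 4 penta-O-benzyl-(−)-epicatechin (3,5,7,3',4'-OBn), via sodium 5,7,3',4'-tetra-O-benzylepicatechin-3-olate 3 (not isolated)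
Conditions: NaH, DMF, 0 °C; then BnBr, n-Bu4NI (cat.), rt
Reagents that add atoms: benzyl bromide (BrCc1ccccc1)
Why: Williamson etherification of the secondary alcohol through its sodium alkoxide; with all phenols capped, C2 cannot epimerise by quinone methide ring opening.

Step 3
Reactants: 4 penta-O-benzyl-(−)-epicatechin
Product: 5 penta-O-benzyl-4β-(2-ethoxyethoxy)epicatechin (2,3-cis-3,4-trans)
Conditions: DDQ (2 equiv), 2-ethoxyethanol (5 equiv), CH2Cl2, rt
Reagents that add atoms: 2-ethoxyethanol (CCOCCO)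
Why: DDQ benzylic C–H oxidation (hydride abstraction) gives the 5,7-dialkoxy-stabilised C4 cation, which the alcohol traps from the β-face anti to the 2-aryl and 3-OBn groups to give the 3,4-trans ether.

Step 4
Reactants: 5 penta-O-benzyl-4β-(2-ethoxyethoxy)epicatechin
Product: 6 penta-O-benzyl-4β-(2-bromophenylthio)epicatechin (2,3-cis-3,4-trans)
Conditions: 2-bromobenzenethiol (3 equiv), BF3·OEt2 (0.2 equiv), CH2Cl2, −78 → −30 °C
Reagents that add atoms: 2-bromobenzenethiol (Sc1ccccc1Br)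
Why: Lewis acid-catalysed SN1 thio exchange (the preparative counterpart of tannin thiolysis), in which the C4 cation is captured by the soft thiol faster than by C8 of a second molecule, again from the β-face.

Step 5
Reactants: 6 penta-O-benzyl-4β-(2-bromophenylthio)epicatechin
Product: 7 penta-O-benzyl-4β-{[2-(3,3-dimethylbut-1-yn-1-yl)phenyl]thio}epicatechin
Conditions: 3,3-dimethylbut-1-yne (3 equiv), PdCl2(MeCN)2 (3 mol%), XPhos (9 mol%), Cs2CO3, MeCN/THF, 70 °C, sealed tube
Reagents that add atoms: 3,3-dimethylbut-1-yne (CC(C)(C)C#C)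
Why: copper-free Sonogashira coupling in which zerovalent palladium inserts into the aryl C–Br bond and couples the acetylide, leaving benzyl ethers, the C4 thioether and all stereocentres untouched.

Step 6
Reactants: 4 penta-O-benzyl-(−)-epicatechin
Product: 8 8-bromo-penta-O-benzyl-(−)-epicatechin
Conditions: NBS (1.05 equiv), CH2Cl2, −78 → 0 °C
Reagents that add atoms: N-bromosuccinimide (O=C1CCC(=O)N1Br)
Why: electrophilic aromatic bromination that goes to C8 of ring A, the most reactive and least hindered position of benzylated flavan-3-ols, which installs the cap against self-condensation.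

Step 7
Reactants: 8 8-bromo-penta-O-benzyl-(−)-epicatechin
Product: 9 8-bromo-penta-O-benzyl-4β-(2-ethoxyethoxy)epicatechin (2,3-cis-3,4-trans)
Conditions: DDQ (2 equiv), 2-ethoxyethanol (5 equiv), CH2Cl2, rt
Reagents that add atoms: 2-ethoxyethanol (CCOCCO)
Why: the same DDQ oxidative benzylic C–H etherification as in step 3, with β-face trapping of the C4 cation.

Step 8
Reactants: 9 8-bromo-penta-O-benzyl-4β-(2-ethoxyethoxy)epicatechin; 7 penta-O-benzyl-4β-{[2-(3,3-dimethylbut-1-yn-1-yl)phenyl]thio}epicatechin (1.2 equiv)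
Product: 10 upper dimer [8-bromo-penta-O-benzylepicatechin]-(4β→8)-[penta-O-benzyl-4β-{[2-(3,3-dimethylbut-1-yn-1-yl)phenyl]thio}epicatechin]
Conditions: BF3·OEt2 (0.5 equiv), 4 Å MS, CH2Cl2, −78 °C
Reagents that add atoms: none
Why: Friedel–Crafts-type interflavan coupling under orthogonal activation, in which the hard Lewis acid ionises only the C4 ether of 9, the thioether of 7 stays latent, the C8 bromine stops 9 from adding to itself, and C8 of 7 attacks the cation from the β-face to set C4 of unit 1 as 4β (3,4-trans).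

Step 9
Reactants: 11 (+)-catechin
Product: 12 tetra-O-benzyl-(+)-catechin (5,7,3',4'-OBn; 3-OH free)
Conditions: BnBr (4.4 equiv), K2CO3, DMF, 0 °C → rt
Reagents that add atoms: benzyl bromide (BrCc1ccccc1)
Why: Williamson ether synthesis of the four phenols only, with no stereocentre touched.

Step 10
Reactants: 12 tetra-O-benzyl-(+)-catechin
Product: 14 penta-O-benzyl-(+)-catechin (3,5,7,3',4'-OBn), via sodium 5,7,3',4'-tetra-O-benzylcatechin-3-olate 13 (not isolated)
Conditions: NaH, DMF, 0 °C; then BnBr, n-Bu4NI (cat.), rt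
Reagents that add atoms: benzyl bromide (BrCc1ccccc1)
Why: Williamson etherification of the secondary alcohol through its sodium alkoxide without change at C2 or C3.

Step 11
Reactants: 5 penta-O-benzyl-4β-(2-ethoxyethoxy)epicatechin; 14 penta-O-benzyl-(+)-catechin (3 equiv)
Product: 15 lower dimer deca-O-benzyl-[epicatechin-(4β→8)-catechin]
Conditions: Me3SiOTf (0.1 equiv), CH2Cl2, −78 °C
Reagents that add atoms: none
Why: Lewis acid-promoted Friedel–Crafts interflavan coupling in which excess 14 outcompetes self-condensation of 5 and its C8 attacks the C4 cation anti to the 2-aryl and 3-OBn groups, setting C4 of unit 3 as 4β (3,4-trans).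

Step 12
Reactants: 10 upper dimer; 15 lower dimer (1.5 equiv)
Product: 16 protected tetramer 8-bromo-icosa-O-benzyl-[epicatechin-(4β→8)-epicatechin-(4β→8)-epicatechin-(4β→8)-catechin] (Br on C8 of unit 1)
Conditions: Ph3PAuNTf2 (10 mol%), 4 Å MS, CH2Cl2, −20 °C → rt
Reagents that add atoms: none
Why: Proposed new method: cationic monovalent gold π-activates the alkyne of 10, the neighbouring sulfur adds 5-endo-dig to give an S-flavanyl benzothiophenium with a C3–Au bond, and heterolysis of its weak S–C4 bond releases the 5,7-dialkoxy-stabilised C4 cation of unit 2 together with neutral 3-aurated 2-tert-butylbenzothiophene (the tert-butyl group and the congested cation disfavour the competing 1,3-shift of the cation to C3); C8 of the upper unit of 15 then attacks the cation from the β-face anti to the 2-aryl and 3-OBn groups, setting the new C4 centre as 4β (3,4-trans), and the proton lost on rearomatisation protodeaurates the aryl gold to close the cycle, so the central bond forms without a stoichiometric thiophile or free strong acid that could scramble the two existing interflavan bonds; the closest known reaction types are gold-catalysed glycosylation with alkyne-tethered thioglycosides and gold-catalysed carbothiolation (or iodocyclisation with S-dealkylation) of ortho-alkynylaryl sulfides, neither shown on a flavan C4 thioether or for interflavan coupling.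

Step 13
Reactants: 16 protected tetramer
Product: 17 the target tetramer epicatechin-(4β→8)-epicatechin-(4β→8)-epicatechin-(4β→8)-catechin (all phenols and 3-OH groups free)
Conditions: H2 (1 atm), Pd(OH)2/C, THF/MeOH/H2O, rt; Sephadex LH-20, lyophilisation
Reagents that add atoms: none
Why: catalytic hydrogenolysis cleaves all twenty benzyl ethers and hydrodebrominates C8 of unit 1 in one operation without touching any stereocentre or interflavan bond.

**Compound list**

1 | (−)-epicatechin, (2R,3R)-2-(3,4-dihydroxyphenyl)chromane-3,5,7-triol | c1c(O)cc(O)c2c1O[C@H](c1ccc(O)c(O)c1)[C@H](O)C2 | starting material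
2 | 5,7,3',4'-tetra-O-benzyl-(−)-epicatechin (2R,3R; 3-OH free) | c1c(OCc3ccccc3)cc(OCc3ccccc3)c2c1O[C@H](c1ccc(OCc3ccccc3)c(OCc3ccccc3)c1)[C@H](O)C2 | intermediate
3 | sodium 5,7,3',4'-tetra-O-benzylepicatechin-3-olate (2R,3R) | c1c(OCc3ccccc3)cc(OCc3ccccc3)c2c1O[C@H](c1ccc(OCc3ccccc3)c(OCc3ccccc3)c1)[C@H]([O-])C2.[Na+] | intermediate
4 | 3,5,7,3',4'-penta-O-benzyl-(−)-epicatechin (2R,3R) | c1c(OCc3ccccc3)cc(OCc3ccccc3)c2c1O[C@H](c1ccc(OCc3ccccc3)c(OCc3ccccc3)c1)[C@H](OCc3ccccc3)C2 | intermediate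
5 | penta-O-benzyl-4β-(2-ethoxyethoxy)epicatechin (2α-aryl, 3α-OBn, 4β-OR; 2,3-cis-3,4-trans) | c1c(OCc3ccccc3)cc(OCc3ccccc3)c2c1O[C@H](c1ccc(OCc3ccccc3)c(OCc3ccccc3)c1)[C@H](OCc3ccccc3)[C@H]2OCCOCC | intermediate
6 | penta-O-benzyl-4β-(2-bromophenylthio)epicatechin (2,3-cis-3,4-trans) | c1c(OCc3ccccc3)cc(OCc3ccccc3)c2c1O[C@H](c1ccc(OCc3ccccc3)c(OCc3ccccc3)c1)[C@H](OCc3ccccc3)[C@H]2Sc1ccccc1Br | intermediate
7 | penta-O-benzyl-4β-{[2-(3,3-dimethylbut-1-yn-1-yl)phenyl]thio}epicatechin (2,3-cis-3,4-trans) | c1c(OCc3ccccc3)cc(OCc3ccccc3)c2c1O[C@H](c1ccc(OCc3ccccc3)c(OCc3ccccc3)c1)[C@H](OCc3ccccc3)[C@H]2Sc1ccccc1C#CC(C)(C)C | intermediate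
8 | 8-bromo-3,5,7,3',4'-penta-O-benzyl-(−)-epicatechin (2R,3R) | Brc1c(OCc3ccccc3)cc(OCc3ccccc3)c2c1O[C@H](c1ccc(OCc3ccccc3)c(OCc3ccccc3)c1)[C@H](OCc3ccccc3)C2 | intermediate
9 | 8-bromo-penta-O-benzyl-4β-(2-ethoxyethoxy)epicatechin (2,3-cis-3,4-trans) | Brc1c(OCc3ccccc3)cc(OCc3ccccc3)c2c1O[C@H](c1ccc(OCc3ccccc3)c(OCc3ccccc3)c1)[C@H](OCc3ccccc3)[C@H]2OCCOCC | intermediate
10 | upper dimer: [8-bromo-penta-O-benzylepicatechin]-(4β→8)-[penta-O-benzyl-4β-{[2-(3,3-dimethylbut-1-yn-1-yl)phenyl]thio}epicatechin] | Brc1c(OCc3ccccc3)cc(OCc3ccccc3)c2c1O[C@H](c1ccc(OCc3ccccc3)c(OCc3ccccc3)c1)[C@H](OCc3ccccc3)[C@H]2c1c(OCc3ccccc3)cc(OCc3ccccc3)c2c1O[C@H](c1ccc(OCc3ccccc3)c(OCc3ccccc3)c1)[C@H](OCc3ccccc3)[C@H]2Sc1ccccc1C#CC(C)(C)C | intermediate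
11 | (+)-catechin, (2R,3S)-2-(3,4-dihydroxyphenyl)chromane-3,5,7-triol | c1c(O)cc(O)c2c1O[C@H](c1ccc(O)c(O)c1)[C@@H](O)C2 | starting material
12 | 5,7,3',4'-tetra-O-benzyl-(+)-catechin (2R,3S; 3-OH free) | c1c(OCc3ccccc3)cc(OCc3ccccc3)c2c1O[C@H](c1ccc(OCc3ccccc3)c(OCc3ccccc3)c1)[C@@H](O)C2 | intermediate
13 | sodium 5,7,3',4'-tetra-O-benzylcatechin-3-olate (2R,3S) | c1c(OCc3ccccc3)cc(OCc3ccccc3)c2c1O[C@H](c1ccc(OCc3ccccc3)c(OCc3ccccc3)c1)[C@@H]([O-])C2.[Na+] | intermediate
14 | 3,5,7,3',4'-penta-O-benzyl-(+)-catechin (2R,3S) | c1c(OCc3ccccc3)cc(OCc3ccccc3)c2c1O[C@H](c1ccc(OCc3ccccc3)c(OCc3ccccc3)c1)[C@@H](OCc3ccccc3)C2 | intermediate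
15 | lower dimer: deca-O-benzyl-[epicatechin-(4β→8)-catechin] | c1c(OCc3ccccc3)cc(OCc3ccccc3)c2c1O[C@H](c1ccc(OCc3ccccc3)c(OCc3ccccc3)c1)[C@H](OCc3ccccc3)[C@H]2c1c(OCc3ccccc3)cc(OCc3ccccc3)c2c1O[C@H](c1ccc(OCc3ccccc3)c(OCc3ccccc3)c1)[C@@H](OCc3ccccc3)C2 | intermediate
16 | protected tetramer: 8-bromo(unit 1)-icosa-O-benzyl-[epicatechin-(4β→8)-epicatechin-(4β→8)-epicatechin-(4β→8)-catechin] | Brc1c(OCc3ccccc3)cc(OCc3ccccc3)c2c1O[C@H](c1ccc(OCc3ccccc3)c(OCc3ccccc3)c1)[C@H](OCc3ccccc3)[C@H]2c1c(OCc3ccccc3)cc(OCc3ccccc3)c2c1O[C@H](c1ccc(OCc3ccccc3)c(OCc3ccccc3)c1)[C@H](OCc3ccccc3)[C@H]2c1c(OCc3ccccc3)cc(OCc3ccccc3)c2c1O[C@H](c1ccc(OCc3ccccc3)c(OCc3ccccc3)c1)[C@H](OCc3ccccc3)[C@H]2c1c(OCc3ccccc3)cc(OCc3ccccc3)c2c1O[C@H](c1ccc(OCc3ccccc3)c(OCc3ccccc3)c1)[C@@H](OCc3ccccc3)C2 | intermediate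
17 | the target arecatannin tetramer, epicatechin-(4β→8)-epicatechin-(4β→8)-epicatechin-(4β→8)-catechin | Oc1cc(O)c2c(c1)O[C@H](c1ccc(O)c(O)c1)[C@H](O)[C@H]2c1c(O)cc(O)c2c1O[C@H](c1ccc(O)c(O)c1)[C@H](O)[C@H]2c1c(O)cc(O)c2c1O[C@H](c1ccc(O)c(O)c1)[C@H](O)[C@H]2c1c(O)cc(O)c2c1O[C@H](c1ccc(O)c(O)c1)[C@@H](O)C2 | target

**Totals and risks**

Total step count: 13. Longest linear sequence: 8 steps (steps 1, 2, 3, 4, 5, 8, 12, 13; compounds 1 → 2 → 4 → 5 → 6 → 7 → 10 → 16 → 17).

The three steps most likely to fail: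

Step 12 (the proposed new gold-catalysed thioether activation). The released C4 cation may recombine at C3 of the aurated benzothiophene, the sulfide may slow the gold catalyst, and capture by the hindered dimer 15 may be slow. The fallback uses only known Lewis acid interflavan chemistry, sets out from 15 and comes back to the route at 16. Dimer 15 (2.5 equiv) is condensed with ether donor 5 (Me3SiOTf 0.1 equiv, CH2Cl2, −78 °C) to give the trimer nucleophile pentadeca-O-benzyl-[epicatechin-(4β→8)-epicatechin-(4β→8)-catechin] F2, which keeps a free C8 on its top unit. F2 (1.5 equiv) is then condensed under the same conditions with the bromo-capped ether donor 9 to give 16. This one-unit-at-a-time chain extension needs neither the dimeric electrophile 10 nor any thioether.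

Step 5 (Sonogashira coupling on 6). Oxidative addition into the electron-rich ortho-thio aryl bromide needs heat, which may damage the ionisable benzylic C4–S bond, and the sulfide may retard palladium. The fallback sets out from 5 and comes back at 7, and changes the handle precursor so that no heating is needed. Compound 5 is exchanged with 2-iodobenzenethiol (BF3·OEt2 0.2 equiv, CH2Cl2, −78 → −30 °C) to give penta-O-benzyl-4β-(2-iodophenylthio)epicatechin F1. Its C–I bond couples with 3,3-dimethylbut-1-yne at room temperature (PdCl2(MeCN)2, XPhos, Cs2CO3, MeCN/THF) to give 7.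

Step 13 (global hydrogenolysis with hydrodebromination). Twenty benzyl ethers must all be removed, the HBr released can attack the acid-labile free procyanidin, and halide or trace sulfur can poison the catalyst. The fallback sets out from 16 and comes back at 17, and takes the bromine off first by organometallic chemistry. Bromine–lithium exchange on 16 (n-BuLi, THF, −78 °C) followed by a methanol quench gives icosa-O-benzyl-[epicatechin-(4β→8)-epicatechin-(4β→8)-epicatechin-(4β→8)-catechin] F3. F3 is then hydrogenolysed under halide-free, neutral conditions (H2, Pd(OH)2/C, THF/MeOH/H2O) to give 17.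

Further compounds
F1 | step 5 | penta-O-benzyl-4β-(2-iodophenylthio)epicatechin (2,3-cis-3,4-trans) | c1c(OCc3ccccc3)cc(OCc3ccccc3)c2c1O[C@H](c1ccc(OCc3ccccc3)c(OCc3ccccc3)c1)[C@H](OCc3ccccc3)[C@H]2Sc1ccccc1I
F2 | step 12 | pentadeca-O-benzyl-[epicatechin-(4β→8)-epicatechin-(4β→8)-catechin] | c1c(OCc3ccccc3)cc(OCc3ccccc3)c2c1O[C@H](c1ccc(OCc3ccccc3)c(OCc3ccccc3)c1)[C@H](OCc3ccccc3)[C@H]2c1c(OCc3ccccc3)cc(OCc3ccccc3)c2c1O[C@H](c1ccc(OCc3ccccc3)c(OCc3ccccc3)c1)[C@H](OCc3ccccc3)[C@H]2c1c(OCc3ccccc3)cc(OCc3ccccc3)c2c1O[C@H](c1ccc(OCc3ccccc3)c(OCc3ccccc3)c1)[C@@H](OCc3ccccc3)C2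
F3 | step 13 | icosa-O-benzyl-[epicatechin-(4β→8)-epicatechin-(4β→8)-epicatechin-(4β→8)-catechin] | c1c(OCc3ccccc3)cc(OCc3ccccc3)c2c1O[C@H](c1ccc(OCc3ccccc3)c(OCc3ccccc3)c1)[C@H](OCc3ccccc3)[C@H]2c1c(OCc3ccccc3)cc(OCc3ccccc3)c2c1O[C@H](c1ccc(OCc3ccccc3)c(OCc3ccccc3)c1)[C@H](OCc3ccccc3)[C@H]2c1c(OCc3ccccc3)cc(OCc3ccccc3)c2c1O[C@H](c1ccc(OCc3ccccc3)c(OCc3ccccc3)c1)[C@H](OCc3ccccc3)[C@H]2c1c(OCc3ccccc3)cc(OCc3ccccc3)c2c1O[C@H](c1ccc(OCc3ccccc3)c(OCc3ccccc3)c1)[C@@H](OCc3ccccc3)C2
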